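**Conventions and assumptions**

- Atom labels follow the indane numbering of the target and are kept for every intermediate: ring A is C1, C2, C3, C3a, C7a; ring B is C3a, C4, C5, C6, C7, C7a. C1′ is the carbinol carbon on C1, and C8 is the central carbon of the C7 side chain (CMe2 bridge, later isopropenyl, later the oxirane carbon).
- Faces: ring B is viewed with C4, C3a, C7a, C7, C6, C5 running clockwise, and β is toward the viewer. In the target the C5 and C6 oxygens, H3a, H1 and the C7a–C1 bond are β; the C3a–C3 bond, H7a, the C7 side chain and the C1 side chain are α.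
- Compounds 1, 8, 27, 28 and 36 are taken to be catalogue chemicals.
- In step 4 the tertiary cation is taken to be captured by acetate, the usual course of this cleavage, and the route is written for the tertiary acetate.

## Analysis of the target

Target 37 is a trans-fused hexahydroindan-2-one, an oplopane-type sesquiterpenoid in which cyclopentanone ring A is fused to cyclohexane ring B, with an exocyclic methylene on C4 and three different esters. Ring B is a chair in which the ring-fusion bonds C3a–C3 and C7a–C1, the C7 oxiranyl group and the C6 2-methylbutanoate are equatorial. The C5 enoate is axial, cis to the C6 oxygen and next to the C4 methylene, and the 1-acetoxyethyl group on C1 is trans to the C7a–C7 bond. There are ten stereocentres: C1, C3a, C5, C6, C7 and C7a in the bicycle, C1′ and C8 on its substituents, and one in each chiral acyl group, together with one (E)-alkene. The sensitive groups are: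

- the β-acetoxy ketone (C2/C1′), which eliminates or retro-aldolises with base and whose C1 is epimerisable;
- the 2,2-disubstituted oxirane, which is labile to acid and fluoride;
- the cis-vicinal C5/C6 esters, which can migrate;
- two 1,1-disubstituted alkenes that must be told apart.

The synthesis is hard because three secondary hydroxyls each need a different acyl group, because C8 sits on a freely rotating side chain, and because the ring-fusion carbon C7a carries no activating group. The plan rests on this last feature. Before ring A exists, C7a is a plain ring B methylene five atoms from C1 along C1–C2–C3–C3a–C7a. The other neighbour of C3a, C4, can be held as a ketal carbon with no hydrogen and no π bond, so a carbenoid at C1 has one five-membered-ring target only.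

## Retrosynthetic reasoning

**Ester and oxirane disconnections (37 back to 26 and 32).** The C6–O acyl bond is cut last, giving 35 and acid 36, because a free C6 hydroxyl is needed to deliver oxygen to the C8=CH2 bond of 34. The oxirane must follow every acidic or fluoride step. The C6 hydroxyl is released from its PMB ether 33 by neutral oxidation, which keeps the neighbouring C5 ester from migrating. The C5–O acyl bond is cut to alcohol 26 and acid 32, and 26 comes from silyl ether 25.

**C1′–H (25, 24 back to 23).** The acetate is traced to carbinol 24 and this to the acetyl group of diketone 23. Because C1 lies between two carbonyls it equilibrates freely, so one catalyst-controlled hydride transfer sets C1′ while C1 settles trans to C7a–C7.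

**C4=CH2 (23 back to 21 and 20).** The methylene is cut to the C4 ketone of 21 and this to ketal 20. The olefination is placed while C1/C2 is still a β-diketone, because its enolate shields C2 without a protecting group. C4 must remain a ketal until ring A is closed.

**C1–C7a, the key disconnection (20 back to 19).** Cutting C1–C7a opens ring A to the 2-diazo-1,3-diketone 19. This is preferred to cutting C2–C3 or C3a–C7a because it turns an unfunctionalised CH2 directly into the ring-fusion stereocentre and needs only a three-carbon arm on C3a. The forward reaction has to choose the equatorial C7a–H bond over the axial one.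

**The arm (19 back to 15).** Diazo transfer traces 19 to β-diketone 18, C-acylation to methyl ketone 16, and alkene oxidation to the allyl compound 15. The C3a–allyl bond is the only carbon–carbon bond to ring B that has to be made.

**Protecting pattern and isopropenyl group (15 back to 11).** The silyl ether 15 comes from alcohol 14, the isopropenyl group of 14 from the tertiary carbinol 13, and the C6 PMB ether of 13 from triol 11. The C5/C6 oxygens are differentiated here, on a cis-diol whose equatorial oxygen can be addressed selectively.

**C3a–allyl and the ketal (11 back to 7 and 8).** Triol 11 comes from triacetate ketal 10 and ketone 9. Ketone 9 is cut at C3a–CH2 to enol acetate 7 and carbonate 8. The enol acetate fixes the enolate on the C3a side, away from the oxygenated C5.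

**C3a–C8 (7 back to 5).** Joining C3a to C8 in the retro direction gives the pinane diol 5. Its rigid cage provides the C7 configuration and the face for the C5/C6 cis-diol. Forward cleavage of this bond releases a regiodefined C4=C3a enol and the three-carbon C7 substituent together.

**The cage (5 back to 1).** Diol 5 comes from enone 4 by syn-dihydroxylation, 4 from ketone 3 by dehydrogenation, and 3 from terpene 1 by cleavage of its exocyclic alkene.

**Side-chain acid (32 back to 27 and 28).** Acid 32 comes from tert-butyl ester 31, acetate 31 from carbinol 30, and 30 from enone 29 by enantioselective reduction. The C2=C3 bond of 29 is cut to diketone 27 and ylide 28.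

## Alternatives that were turned down

**Alternative 1:** The disconnection cuts C7a–C7 and C1–C1′ in one operation. In the forward sense a Lewis acid promotes γ-attack of allylsilane A3 on cyclopentenone A2, which also creates the isopropenyl group, and the resulting enolate is trapped by aldehyde A4 to give cyclopentanone A1.

- For: it is convergent, it forms two skeletal bonds and four stereocentres in one flask, and it makes C1′ by an aldol reaction and not by a reduction. On bond count and convergence it is stronger than the chosen plan.
- Against: C7 arises from an open transition state between two chiral partners, so its configuration relative to C7a is not securely predictable. The aldol configuration at C1′ has only 1,2-induction behind it. A1 still lacks ring B: C5 is a CH2O carbon that must be oxidised and joined to C4, creating the axial C5 oxygen late.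
- Comparison: the chosen plan forms one bond in its key step, but every ring B stereocentre is fixed beforehand in a rigid cage, and the key step has to control only C7a.

**Alternative 2:** The disconnection cuts C1–C2 and the C1′–O bond of an isoxazoline. In the forward sense oxime A6 is oxidised to a nitrile oxide that adds across the (E)-propenyl group on C7a, closing ring A and the heterocycle to give A5.

- For: the suprafacial cycloaddition ties the C1/C1′ relationship to alkene geometry, and the isoxazoline masks the β-hydroxy ketone until late. On protection of the aldol unit and on C1′ control without a chiral catalyst it is stronger than the chosen plan.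
- Against: both the C3a arm and a stereodefined propenyl group on C7a must already be in place, so C7a has to be built by a separate carbon–carbon bond formation next to C7. The face of the cycloaddition across a trans-diequatorial tether is not secured. The N–O bond must later be cleaved reductively beside two 1,1-disubstituted alkenes.
- Comparison: the chosen plan needs no substituent on C7a at all and reaches its precursor in fewer operations, at the price of a catalyst-controlled reduction for C1′.

**Alternative 3:** The disconnection cuts C3a–C7a, C2–C3 and C1–C2. In the forward sense cobalt-mediated cyclocarbonylation of the acyclic enyne A8 closes ring B and the cyclopentenone together to give A7.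

- For: three carbon–carbon bonds and both rings form in one step, which no other plan matches.
- Against: A7 is a C1=C7a enone, so C7a and C1 have to be set afterwards by a conjugate reduction whose trans outcome is not assured, and C3a is set in the cyclisation with only remote control. Six-membered ring formation from a 1,7-enyne is the less favourable case of this reaction. The C4 oxygen must still be turned into the methylene next to an epimerisable C3a. A8 carries five stereocentres that must be assembled linearly.
- Comparison: the chosen plan delivers the ring fusion at the right oxidation level and, through the equatorial C–H bond, with the trans relationship built in.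

Key step: step 14

## Route

Step 1
Reactants: 1 (1R,5R)-(+)-β-pinene
Product: 3 (1S,5R)-(−)-nopinone, via spiro-ozonide 2 (not isolated)
Conditions: O3, CH2Cl2, −78 °C; then Me2S, −78 °C → rt
Reagents that add atoms: ozone, [O-][O+]=O
Why: Ozonolysis of the exocyclic alkene (Criegee pathway) with reductive work-up gives the C4 ketone; no stereocentre is touched.

Step 2
Reactants: 3 (1S,5R)-(−)-nopinone
Product: 4 (1S,5S)-apoverbenone
Conditions: 2-iodoxybenzoic acid (IBX, 2 equiv), DMSO/toluene, 75 °C
Reagents that add atoms: none
Why: IBX α,β-dehydrogenation of a ketone; the bridgehead C3a cannot enolise, so unsaturation can only enter at C5=C6, and the bridgeheads prevent over-oxidation.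

Step 3
Reactants: 4 (1S,5S)-apoverbenone
Product: 5 (1S,3R,4R,5R)-3,4-dihydroxy-6,6-dimethylbicyclo[3.1.1]heptan-2-one (C5 and C6 hydroxyls cis, on the face opposite the CMe2 bridge)
Conditions: OsO4 (2 mol %), N-methylmorpholine N-oxide, acetone/H2O, rt
Reagents that add atoms: N-methylmorpholine N-oxide, C[N+]1([O-])CCOCC1 (oxygen relayed through OsO4, O=[Os](=O)(=O)=O); water, O
Why: Upjohn syn-dihydroxylation of the only alkene; the methyl group of the CMe2 bridge that lies over the enone blocks one face, so both oxygens should enter anti to C8. This sets C5 and C6 cis to each other and trans to the C7–C8 bond.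

Step 4
Reactants: 5 (1S,3R,4R,5R)-3,4-dihydroxy-6,6-dimethylbicyclo[3.1.1]heptan-2-one
Product: 7 enol tetraacetate (cyclohexene with C4(OAc)=C3a, C5 β-OAc, C6 β-OAc, C7 α-CMe2OAc), via nopinone diacetate 6 (not isolated)
Conditions: Ac2O, Zn(OAc)2, BF3·OEt2, 0 °C → rt
Reagents that add atoms: acetic anhydride, CC(=O)OC(C)=O
Why: After fast O-acetylation, Lewis-acid activation of the ketone triggers strain-driven heterolysis of the C3a–C8 cyclobutane bond, the known cyclobutane cleavage of nopinones. The enol is acetylated on the C3a side only, the tertiary cation is captured as the acetate, and C5, C6 and C7 are untouched.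

Step 5
Reactants: 7 enol tetraacetate; 8 allyl methyl carbonate
Product: 9 2-allyl ketone triacetate (C4 ketone, C3a α-allyl, C5 β-OAc, C6 β-OAc, C7 α-CMe2OAc)
Conditions: Pd2(dba)3·CHCl3 (2.5 mol %), dppe (10 mol %), Bu3SnOMe (20 mol %), dioxane, 80 °C
Reagents that add atoms: none
Why: Tsuji–Trost allylation of an enol acetate: Bu3SnOMe cleaves only the enol ester to a tin enolate, which attacks the π-allylpalladium complex at C3a. Approach anti to the pseudo-axial C5 acetate should give the equatorial α-allyl group, which is also the thermodynamic epimer.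

Step 6
Reactants: 9 2-allyl ketone triacetate
Product: 10 C4 ethylene ketal triacetate
Conditions: Me3SiOCH2CH2OSiMe3, Me3SiOTf (5 mol %), CH2Cl2, −78 → −20 °C
Reagents that add atoms: 1,2-bis(trimethylsilyloxy)ethane, C[Si](C)(C)OCCO[Si](C)(C)C
Why: Ketalisation under silyl triflate catalysis (Noyori conditions) runs at low temperature without enolisation, so C3a and C5 keep their configuration. From here on C4 bears no hydrogen.

Step 7
Reactants: 10 C4 ethylene ketal triacetate
Product: 11 ketal triol (C5 β-OH, C6 β-OH, C8 tertiary OH)
Conditions: LiAlH4, THF, 0 °C → rt; aqueous NaOH work-up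
Reagents that add atoms: none
Why: Hydride reduction removes the two secondary acetates and the hindered tertiary acetate in one operation; ketal and allyl group are inert.

Step 8
Reactants: 11 ketal triol
Product: 13 C6 PMB ether (C5 β-OH and C8 OH free), via stannylene acetal 12 (not isolated)
Conditions: Bu2SnO, toluene, reflux (−H2O); then 4-methoxybenzyl chloride, Bu4NI, 90 °C
Reagents that add atoms: 4-methoxybenzyl chloride, COc1ccc(CCl)cc1
Why: Stannylene-acetal-mediated alkylation of a cis-1,2-diol takes place at the equatorial oxygen, here O6; the axial C5 hydroxyl and the tertiary hydroxyl do not react.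

Step 9
Reactants: 13 C6 PMB ether
Product: 14 isopropenyl alcohol (C7 α-isopropenyl, C6 β-OPMB, C5 β-OH)
Conditions: Ph2S[OC(CF3)2Ph]2 (Martin sulfurane, 1.5 equiv), CH2Cl2, −40 → 0 °C
Reagents that add atoms: none
Why: Martin sulfurane dehydrates tertiary alcohols at low temperature, while the hindered secondary C5 hydroxyl is returned on work-up. Loss of a methyl hydrogen is expected, because removal of H7 needs a rotamer with both methyls gauche to the ring and would give an isopropylidene group strained against the C6 ether.

Step 10
Reactants: 14 isopropenyl alcohol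
Product: 15 C5 TBS ether (C4 ketal, C3a α-allyl, C7 α-isopropenyl, C6 β-OPMB, C5 β-OTBS)
Conditions: tBuMe2SiOTf, 2,6-lutidine, CH2Cl2, −78 → 0 °C
Reagents that add atoms: tert-butyldimethylsilyl triflate, CC(C)(C)[Si](C)(C)OS(=O)(=O)C(F)(F)F
Why: Silyl triflate silylation of the hindered axial hydroxyl. TBS is chosen to outlast the later ketal hydrolysis, and PMB/TBS are removable independently of each other.

Step 11
Reactants: 15 C5 TBS ether
Product: 16 methyl ketone (C3a α-CH2COCH3)
Conditions: PdCl2 (10 mol %), CuCl (30 mol %), O2 (1 atm), DMF/H2O 7:1, rt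
Reagents that add atoms: water, O
Why: Wacker–Tsuji oxidation converts the monosubstituted allyl alkene to the methyl ketone; the 1,1-disubstituted isopropenyl group reacts far more slowly.

Step 12
Reactants: 16 methyl ketone
Product: 18 β-diketone (C3a α-CH2COCH2COCH3), via lithium enolate 17 (not isolated)
Conditions: LiN(iPr)2 (2.2 equiv), THF, −78 °C; 1-acetylbenzotriazole, −78 → −20 °C; aqueous NH4Cl
Reagents that add atoms: 1-acetyl-1H-benzotriazole, CC(=O)n1nnc2ccccc12
Why: Kinetic deprotonation at the methyl group and C-acylation of the enolate with an N-acylbenzotriazole gives the 1,3-diketone; the second equivalent of base takes up the acidic product.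

Step 13
Reactants: 18 β-diketone
Product: 19 2-diazo-1,3-diketone (C3a α-CH2COC(N2)COCH3; C4 ketal, C5 β-OTBS, C6 β-OPMB, C7 α-isopropenyl)
Conditions: 4-acetamidobenzenesulfonyl azide, Et3N, MeCN, 0 °C → rt
Reagents that add atoms: 4-acetamidobenzenesulfonyl azide, CC(=O)Nc1ccc(cc1)S(=O)(=O)N=[N+]=[N-]
Why: Regitz diazo transfer to the activated methylene between the two carbonyls.

Step 14
Reactants: 19 2-diazo-1,3-diketone
Product: 20 1-acetyl trans-hydrindan-2-one ketal (H3a β, H7a α, C1 acetyl α; C4 ketal, C5 β-OTBS, C6 β-OPMB, C7 α-isopropenyl)
Conditions: Rh2(OAc)4 (1 mol %), CH2Cl2, 40 °C, slow addition of 19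
Reagents that add atoms: none
Why: Rh2(OAc)4 attacks the diazo carbon C1, N2 leaves, and the electrophilic rhodium carbenoid inserts into a C7a–H bond through a concerted, asynchronous three-centre transition state, with retention at C7a and release of the catalyst. The closest known reaction type is the Rh2(OAc)4-catalysed intramolecular 1,5 C–H insertion of 2-diazo-1,3-dicarbonyl compounds to 2-acylcyclopentanones. Ring A closes as a five-membered ring by 1,5-insertion through a chair-like six-centre array (C1, C2, C3, C3a, C7a, H) exocyclic to ring B. C7a is set by the choice between its two diastereotopic hydrogens: the ring B chair is held by the equatorial C7 and C6 substituents with the C3a arm equatorial, so the exposed equatorial C7a–H should react and give the diequatorial, trans fusion, whereas the axial hydrogen would lead to a cis-hydrindane. C1 is a β-diketone carbon and should settle by enolisation with the acetyl group trans to the C7a–C7 bond. Site selectivity is needed and rests on C4 being a ketal carbon without hydrogen or π bond, which leaves C7a as the only 1,5 position; the allylic C7–H and the C5–H next to oxygen would require six-membered rings and cyclopropanation of the isopropenyl group a medium ring. A dirhodium carboxylate at high dilution is used because it favours C–H insertion over oxonium-ylide formation at the ketal oxygens. C3a, C5, C6 and C7 are not involved.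

Step 15
Reactants: 20 1-acetyl trans-hydrindan-2-one ketal
Product: 21 trione (C4 ketone; 1-acetyl-2-ketone unchanged)
Conditions: pyridinium p-toluenesulfonate, acetone/H2O 9:1, 55 °C
Reagents that add atoms: water, O
Why: Acid-catalysed ketal hydrolysis under conditions that secondary TBS and PMB ethers normally survive. The trans fusion should hold at C3a because the cis isomer would place C3 syn-axial to the C5 silyl ether.

Step 16
Reactants: 21 trione
Product: 23 C4 methylene diketone, via potassium diketonate 22 (not isolated)
Conditions: KN(SiMe3)2 (1.05 equiv), THF, −78 °C; then Ph3P=CH2 (from Ph3PCH3Br and KN(SiMe3)2, 3 equiv), 0 °C → rt; aqueous NH4Cl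
Reagents that add atoms: methyltriphenylphosphonium bromide, C[P+](c1ccccc1)(c1ccccc1)c1ccccc1.[Br-]
Why: Wittig methylenation; the β-diketone is first converted to its delocalised enolate, which does not react with the ylide, so C4 is the only ketone available. The C6 benzyl-type ether is a poor leaving group, which limits β-elimination.

Step 17
Reactants: 23 C4 methylene diketone
Product: 24 β-hydroxy ketone ((1′S)-1-hydroxyethyl on C1, α)
Conditions: RuCl(TsDPEN)(p-cymene) (2 mol %, enantiomer as required for 24), HCO2H/Et3N 5:2, CH2Cl2, rt
Reagents that add atoms: none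
Why: Noyori-type asymmetric transfer hydrogenation with dynamic kinetic resolution: the methyl ketone is the less hindered and more activated carbonyl, and the catalyst enantiomer that gives the (S)-carbinol is chosen by trial. C1 interconverts through the enol and ends trans to C7a–C7; the remaining dialkyl ketone C2 and the alkenes are not reduced.

Step 18
Reactants: 24 β-hydroxy ketone
Product: 25 β-acetoxy ketone
Conditions: Ac2O, pyridine, DMAP (cat.), CH2Cl2, 0 °C
Reagents that add atoms: acetic anhydride, CC(=O)OC(C)=O
Why: Acetylation under mild, weakly basic conditions at low temperature, which should avoid elimination of the new β-acetoxy ketone.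

Step 19
Reactants: 25 β-acetoxy ketone
Product: 26 C5 allylic alcohol (C5 β-OH; C6 β-OPMB)
Conditions: HF·pyridine, pyridine, THF, 0 °C → rt
Reagents that add atoms: none
Why: Buffered acidic fluoride removes the TBS ether without exposing the β-acetoxy ketone to base; the PMB ether is stable.

Step 20
Reactants: 27 butane-2,3-dione; 28 tert-butyl (triphenyl-λ5-phosphanylidene)acetate
Product: 29 tert-butyl (E)-3-methyl-4-oxopent-2-enoate
Conditions: CH2Cl2, 0 °C → rt
Reagents that add atoms: none
Why: Wittig mono-olefination of an activated 1,2-diketone with a stabilised ylide; the ester should end trans to the acetyl group (E).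

Step 21
Reactants: 29 tert-butyl (E)-3-methyl-4-oxopent-2-enoate
Product: 30 tert-butyl (2E,4S)-4-hydroxy-3-methylpent-2-enoate
Conditions: (R)-2-methyl-CBS-oxazaborolidine (10 mol %), catecholborane, toluene, −78 °C
Reagents that add atoms: none
Why: Corey–Bakshi–Shibata reduction of an enone; with the alkenyl group as the large substituent and methyl as the small one, the (R)-catalyst should deliver the (S)-alcohol.

Step 22
Reactants: 30 tert-butyl (2E,4S)-4-hydroxy-3-methylpent-2-enoate
Product: 31 tert-butyl (2E,4S)-4-acetoxy-3-methylpent-2-enoate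
Conditions: Ac2O, pyridine, DMAP (cat.), CH2Cl2, 0 °C → rt
Reagents that add atoms: acetic anhydride, CC(=O)OC(C)=O
Why: Standard acetylation; the (E)-geometry prevents lactonisation.

Step 23
Reactants: 31 tert-butyl (2E,4S)-4-acetoxy-3-methylpent-2-enoate
Product: 32 (2E,4S)-4-acetoxy-3-methylpent-2-enoic acid
Conditions: CF3CO2H, CH2Cl2, 0 °C → rt
Reagents that add atoms: none
Why: Acidolysis of the tert-butyl ester leaves the acetate in place; ionisation of the allylic acetate is disfavoured by the conjugated carboxyl group.

Step 24
Reactants: 26 C5 allylic alcohol; 32 (2E,4S)-4-acetoxy-3-methylpent-2-enoic acid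
Product: 33 C5 enoate (C6 β-OPMB)
Conditions: DCC, DMAP (0.2 equiv), CH2Cl2, 0 °C → rt
Reagents that add atoms: none
Why: Steglich esterification of the axial allylic hydroxyl under near-neutral conditions tolerated by the β-acetoxy ketone.

Step 25
Reactants: 33 C5 enoate
Product: 34 C6 alcohol (C6 β-OH, C5 β-enoate)
Conditions: DDQ, CH2Cl2/pH 7 buffer, 0 °C → rt
Reagents that add atoms: none
Why: Oxidative PMB cleavage at neutral pH frees the C6 hydroxyl without the base or fluoride that would promote C5-to-C6 acyl migration.

Step 26
Reactants: 34 C6 alcohol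
Product: 35 epoxy alcohol ((2S)-2-methyloxiran-2-yl on C7)
Conditions: VO(acac)2 (5 mol %), tBuOOH, CH2Cl2, 0 °C → rt
Reagents that add atoms: tert-butyl hydroperoxide, CC(C)(C)OO
Why: Vanadium-catalysed hydroxyl-directed epoxidation of a homoallylic alcohol: in the rotamer with H7 eclipsing C8=CH2 the alkene face turned toward the gauche equatorial C6 oxygen is oxidised, which corresponds to the (S)-oxirane. The C4 methylene lies antiperiplanar to the C6–O bond and cannot be reached, and the enoate is electron-poor.

Step 27
Reactants: 35 epoxy alcohol; 36 (R)-2-methylbutanoic acid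
Product: 37 target
Conditions: DCC, DMAP (0.3 equiv), CH2Cl2, 0 °C → rt
Reagents that add atoms: none
Why: Steglich esterification of the C6 hydroxyl without acid, so the oxirane and the β-acetoxy ketone should survive; the α-stereocentre of the acid is not activated as a ketene under these conditions.

## Compound list

1 | (1R,5R)-(+)-β-pinene | C=C1CC[C@@H]2C[C@H]1C2(C)C | starting material
2 | spiro-ozonide of 1 (1,2,4-trioxolane at C4, spiro carbon not defined; not isolated) | C1OOC2(O1)CC[C@@H]3C[C@H]2C3(C)C | intermediate
3 | (1S,5R)-(−)-nopinone | O=C1CC[C@@H]2C[C@H]1C2(C)C | intermediate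
4 | (1S,5S)-apoverbenone (6,6-dimethylbicyclo[3.1.1]hept-3-en-2-one) | O=C1C=C[C@@H]2C[C@H]1C2(C)C | intermediate
5 | (1S,3R,4R,5R)-3,4-dihydroxy-6,6-dimethylbicyclo[3.1.1]heptan-2-one | O=C1[C@H](O)[C@H](O)[C@@H]2C[C@H]1C2(C)C | intermediate
6 | 3,4-diacetate of 5 (not isolated) | O=C1[C@H](OC(C)=O)[C@H](OC(C)=O)[C@@H]2C[C@H]1C2(C)C | intermediate
7 | enol tetraacetate: C4(OAc)=C3a cyclohexene, C5 β-OAc, C6 β-OAc, C7 α-(2-acetoxypropan-2-yl) | CC(=O)OC1=CC[C@H](C(C)(C)OC(C)=O)[C@@H](OC(C)=O)[C@H]1OC(C)=O | intermediate
8 | allyl methyl carbonate | C=CCOC(=O)OC | starting material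
9 | C4 ketone, C3a α-allyl, C5 β-OAc, C6 β-OAc, C7 α-(2-acetoxypropan-2-yl) | C=CC[C@@H]1C[C@H](C(C)(C)OC(C)=O)[C@@H](OC(C)=O)[C@@H](OC(C)=O)C1=O | intermediate
10 | C4 ethylene ketal of 9 | C=CC[C@@H]1C[C@H](C(C)(C)OC(C)=O)[C@@H](OC(C)=O)[C@@H](OC(C)=O)C12OCCO2 | intermediate
11 | ketal triol: C5 β-OH, C6 β-OH, C7 α-(2-hydroxypropan-2-yl), C3a α-allyl | C=CC[C@@H]1C[C@H](C(C)(C)O)[C@@H](O)[C@@H](O)C12OCCO2 | intermediate
12 | O5,O6-dibutylstannylene acetal of 11 (not isolated) | C=CC[C@@H]1C[C@H](C(C)(C)O)[C@H]3O[Sn](CCCC)(CCCC)O[C@H]3C12OCCO2 | intermediate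
13 | C6 β-O-(4-methoxybenzyl) ether, C5 β-OH, C7 α-(2-hydroxypropan-2-yl) | C=CC[C@@H]1C[C@H](C(C)(C)O)[C@@H](OCc3ccc(OC)cc3)[C@@H](O)C12OCCO2 | intermediate
14 | C7 α-isopropenyl, C6 β-OPMB, C5 β-OH, C4 ketal, C3a α-allyl | C=CC[C@@H]1C[C@H](C(C)=C)[C@@H](OCc3ccc(OC)cc3)[C@@H](O)C12OCCO2 | intermediate
15 | C5 β-OTBS ether of 14 | C=CC[C@@H]1C[C@H](C(C)=C)[C@@H](OCc3ccc(OC)cc3)[C@@H](O[Si](C)(C)C(C)(C)C)C12OCCO2 | intermediate
16 | methyl ketone: C3a α-(2-oxopropyl) | CC(=O)C[C@@H]1C[C@H](C(C)=C)[C@@H](OCc3ccc(OC)cc3)[C@@H](O[Si](C)(C)C(C)(C)C)C12OCCO2 | intermediate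
17 | lithium enolate of 16 at the methyl group (not isolated) | [Li+].[O-]C(=C)C[C@@H]1C[C@H](C(C)=C)[C@@H](OCc3ccc(OC)cc3)[C@@H](O[Si](C)(C)C(C)(C)C)C12OCCO2 | intermediate
18 | β-diketone: C3a α-(2,4-dioxopentyl) | CC(=O)CC(=O)C[C@@H]1C[C@H](C(C)=C)[C@@H](OCc3ccc(OC)cc3)[C@@H](O[Si](C)(C)C(C)(C)C)C12OCCO2 | intermediate
19 | 2-diazo-1,3-diketone: C3a α-(3-diazo-2,4-dioxopentyl), C4 ketal, C5 β-OTBS, C6 β-OPMB, C7 α-isopropenyl | CC(=O)C(=[N+]=[N-])C(=O)C[C@@H]1C[C@H](C(C)=C)[C@@H](OCc3ccc(OC)cc3)[C@@H](O[Si](C)(C)C(C)(C)C)C12OCCO2 | intermediate
20 | 1-acetyl trans-hydrindan-2-one, C4 ethylene ketal: H3a β, H7a α, C1 acetyl α, C5 β-OTBS, C6 β-OPMB, C7 α-isopropenyl | O1CCOC12[C@@H]3CC(=O)[C@H](C(C)=O)[C@H]3[C@H](C(C)=C)[C@@H](OCc4ccc(OC)cc4)[C@H]2O[Si](C)(C)C(C)(C)C | intermediate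
21 | trione: C4 ketone of 20 | O=C1[C@@H]2CC(=O)[C@H](C(C)=O)[C@H]2[C@H](C(C)=C)[C@@H](OCc3ccc(OC)cc3)[C@H]1O[Si](C)(C)C(C)(C)C | intermediate
22 | potassium enolate of the 1-acetyl-2-ketone unit of 21 (not isolated) | O=C1[C@@H]2CC(=O)C(=C(C)[O-])[C@H]2[C@H](C(C)=C)[C@@H](OCc3ccc(OC)cc3)[C@H]1O[Si](C)(C)C(C)(C)C.[K+] | intermediate
23 | 1-acetyl-4-methylidene trans-hydrindan-2-one, C5 β-OTBS, C6 β-OPMB | C=C1[C@@H]2CC(=O)[C@H](C(C)=O)[C@H]2[C@H](C(C)=C)[C@@H](OCc3ccc(OC)cc3)[C@H]1O[Si](C)(C)C(C)(C)C | intermediate
24 | 1-[(1S)-1-hydroxyethyl] ketone | C=C1[C@@H]2CC(=O)[C@H]([C@H](C)O)[C@H]2[C@H](C(C)=C)[C@@H](OCc3ccc(OC)cc3)[C@H]1O[Si](C)(C)C(C)(C)C | intermediate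
25 | 1-[(1S)-1-acetoxyethyl] ketone, C5 β-OTBS, C6 β-OPMB | C=C1[C@@H]2CC(=O)[C@H]([C@H](C)OC(C)=O)[C@H]2[C@H](C(C)=C)[C@@H](OCc3ccc(OC)cc3)[C@H]1O[Si](C)(C)C(C)(C)C | intermediate
26 | C5 β-alcohol of 25 | C=C1[C@@H]2CC(=O)[C@H]([C@H](C)OC(C)=O)[C@H]2[C@H](C(C)=C)[C@@H](OCc3ccc(OC)cc3)[C@H]1O | intermediate
27 | butane-2,3-dione | CC(=O)C(C)=O | starting material
28 | tert-butyl (triphenyl-λ5-phosphanylidene)acetate | CC(C)(C)OC(=O)C=P(c1ccccc1)(c1ccccc1)c1ccccc1 | starting material
29 | tert-butyl (E)-3-methyl-4-oxopent-2-enoate | CC(=O)/C(C)=C/C(=O)OC(C)(C)C | intermediate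
30 | tert-butyl (2E,4S)-4-hydroxy-3-methylpent-2-enoate | C[C@H](O)/C(C)=C/C(=O)OC(C)(C)C | intermediate
31 | tert-butyl (2E,4S)-4-acetoxy-3-methylpent-2-enoate | C[C@H](OC(C)=O)/C(C)=C/C(=O)OC(C)(C)C | intermediate
32 | (2E,4S)-4-acetoxy-3-methylpent-2-enoic acid | C[C@H](OC(C)=O)/C(C)=C/C(=O)O | intermediate
33 | C5 β-[(2E,4S)-4-acetoxy-3-methylpent-2-enoate], C6 β-OPMB | C=C1[C@@H]2CC(=O)[C@H]([C@H](C)OC(C)=O)[C@H]2[C@H](C(C)=C)[C@@H](OCc3ccc(OC)cc3)[C@H]1OC(=O)/C=C(\C)[C@H](C)OC(C)=O | intermediate
34 | C6 β-alcohol of 33 | C=C1[C@@H]2CC(=O)[C@H]([C@H](C)OC(C)=O)[C@H]2[C@H](C(C)=C)[C@@H](O)[C@H]1OC(=O)/C=C(\C)[C@H](C)OC(C)=O | intermediate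
35 | C7 α-[(2S)-2-methyloxiran-2-yl], C6 β-OH | C=C1[C@@H]2CC(=O)[C@H]([C@H](C)OC(C)=O)[C@H]2[C@H]([C@@]3(C)CO3)[C@@H](O)[C@H]1OC(=O)/C=C(\C)[C@H](C)OC(C)=O | intermediate
36 | (R)-2-methylbutanoic acid | CC[C@@H](C)C(=O)O | starting material
37 | (1S,3aR,5S,6R,7S,7aR)-1-[(1S)-1-acetoxyethyl]-4-methylidene-7-[(2S)-2-methyloxiran-2-yl]-6-{[(2R)-2-methylbutanoyl]oxy}-2-oxooctahydro-1H-inden-5-yl (2E,4S)-4-acetoxy-3-methylpent-2-enoate | C=C1[C@@H]2CC(=O)[C@H]([C@H](C)OC(C)=O)[C@H]2[C@H]([C@@]2(C)CO2)[C@@H](OC(=O)[C@H](C)CC)[C@H]1OC(=O)/C=C(\C)[C@H](C)OC(C)=O | target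

## Step count and least certain steps

Total: 27 steps. Longest linear sequence: 23 steps (steps 1–19 and 24–27 from 1); the side-chain acid 32 takes 4 steps (20–23). The key-step precursor 19 is reached in 13 steps.

**Step 14 (key step).** The most likely failure is poor discrimination between the two C7a–H bonds, so that insertion into the axial bond gives cis-fused material; both paths pass through five-membered transition-state rings, and only the chair geometry separates them.

**Step 4.** The most likely failure is loss of the C6 acetate by β-elimination from the Lewis-acid-activated ketone, or its participation at the cation, because a β-leaving group is present while the carbonyl is activated. Fallback, from 4 to 7: the order of oxygenation and cleavage is reversed. Enone 4 is cleaved under the same acetylating Lewis-acid conditions to the dienyl acetate F1, which has no β-oxygen. The non-oxygenated C5=C6 bond of F1 is dihydroxylated anti to the C7 side chain (OsO4, N-methylmorpholine N-oxide) to the diol F2, and acetylation (Ac2O, pyridine) gives 7.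

**Step 9.** The most likely failure is proton loss from C7 giving the isopropylidene isomer, or consumption of the free C5 hydroxyl, since the dehydration is under kinetic control only. Fallback, from 13 to 14: the C5 hydroxyl is acetylated (Ac2O, pyridine, DMAP) to the C5 acetate F3. The tertiary alcohol is then dehydrated by E2 elimination through its chlorosulfite (SOCl2, pyridine, −20 °C) to the isopropenyl acetate F4, and methanolysis (K2CO3, MeOH) returns 14.

**Step 15.** The most likely failure is slow ketal hydrolysis, because the oxocarbenium ion at C4 is destabilised by the C5 oxygen, so that the C5 silyl ether is lost first. Fallback, from 20 to 21: global cleavage is accepted. Aqueous HCl in THF removes ketal and silyl ether to give the C5 hydroxy trione F5. Re-silylation with tBuMe2SiOTf and 2,6-lutidine, with the diketone enol silyl ether hydrolysed on work-up, gives 21.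

**Step 17.** The most likely failure is hydride delivery to the wrong face of the acetyl group or to the ring ketone, because the catalyst must override the bias of a chelating, largely enolised diketone. Fallback, from 23 to 25: a substrate-controlled reduction of the acetyl group is used (NaBH4, MeOH, −78 °C). If it gives the (1′R)-carbinol F6, a Mitsunobu reaction with acetic acid (PPh3, diisopropyl azodicarboxylate) inverts C1′ and installs the acetate in one operation, giving 25 directly.

**Step 26.** The most likely failure is low facial selectivity, because the isopropenyl group rotates freely, together with migration of the C5 acyl group to the free C6 hydroxyl. Fallback, from 34 to 37: the C6 hydroxyl is esterified first with 36 (DCC, DMAP) to give the triene diester F7. The isopropenyl group, the most electron-rich alkene, is then epoxidised without direction by dimethyldioxirane in acetone at 0 °C, and the two oxirane epimers are separated to give 37. This gives up stereocontrol at C8 in exchange for never exposing a free hydroxyl next to the C5 ester.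

## Further compounds

F1 | step 4 | dienyl acetate: C4(OAc)=C3a, C5=C6, C7 α-(2-acetoxypropan-2-yl) | CC(=O)OC1=CC[C@H](C(C)(C)OC(C)=O)C=C1
F2 | step 4 | C5,C6 β-cis-diol of the C4 enol acetate | CC(=O)OC1=CC[C@H](C(C)(C)OC(C)=O)[C@@H](O)[C@H]1O
F3 | step 9 | C5 β-acetate of 13 | C=CC[C@@H]1C[C@H](C(C)(C)O)[C@@H](OCc3ccc(OC)cc3)[C@@H](OC(C)=O)C12OCCO2
F4 | step 9 | C5 β-acetate of 14 | C=CC[C@@H]1C[C@H](C(C)=C)[C@@H](OCc3ccc(OC)cc3)[C@@H](OC(C)=O)C12OCCO2
F5 | step 15 | C5 β-hydroxy trione | O=C1[C@@H]2CC(=O)[C@H](C(C)=O)[C@H]2[C@H](C(C)=C)[C@@H](OCc3ccc(OC)cc3)[C@H]1O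
F6 | step 17 | (1′R) epimer of 24 | C=C1[C@@H]2CC(=O)[C@H]([C@@H](C)O)[C@H]2[C@H](C(C)=C)[C@@H](OCc3ccc(OC)cc3)[C@H]1O[Si](C)(C)C(C)(C)C
F7 | step 26 | triene diester (37 with isopropenyl in place of the oxirane) | C=C1[C@@H]2CC(=O)[C@H]([C@H](C)OC(C)=O)[C@H]2[C@H](C(C)=C)[C@@H](OC(=O)[C@H](C)CC)[C@H]1OC(=O)/C=C(\C)[C@H](C)OC(C)=O
A1 | alternative 1 | 2,3,4-trisubstituted cyclopentanone from the Sakurai–aldol union | C[Si](C)(C)C#C[C@@H]1CC(=O)[C@H]([C@H](C)O)[C@H]1[C@H](C(C)=C)[C@@H]2COC(C)(C)O2
A2 | alternative 1 | 4-[(trimethylsilyl)ethynyl]cyclopent-2-enone | C[Si](C)(C)C#C[C@@H]1CC(=O)C=C1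
A3 | alternative 1 | (E)-allylsilane carrying the dioxolane | C[Si](C)(C)C/C(C)=C/[C@@H]1COC(C)(C)O1
A4 | alternative 1 | acetaldehyde | CC=O
A5 | alternative 2 | cyclopentane-fused isoxazoline | C=C1[C@@H]2CC3=NO[C@@H](C)[C@@H]3[C@H]2[C@H](C(C)=C)[C@H]3OC(C)(C)O[C@@H]13
A6 | alternative 2 | aldoxime with (E)-propenyl group on C7a | C=C1[C@H](CC=NO)[C@@H](/C=C/C)[C@H](C(C)=C)[C@H]2OC(C)(C)O[C@@H]12
A7 | alternative 3 | tricyclic hydrindenone (C1=C7a enone) | COc1ccc(CO[C@@H]2[C@@H]3CC(=O)C([C@H](C)O[Si](C)(C)C(C)(C)C)=C3[C@H](C(C)=C)[C@H]4OC(C)(C)O[C@H]42)cc1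
A8 | alternative 3 | acyclic 1,7-enyne | C=C[C@@H](OCc1ccc(OC)cc1)[C@@H]2OC(C)(C)O[C@@H]2[C@@H](C(C)=C)C#C[C@H](C)O[Si](C)(C)C(C)(C)C
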